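**Retrosynthetic overview**
1. Target ⇐ hydrogenolysis of two aryl benzyl ethers ⇐ tetrahydrofuran (the only ring, closed last) by 5-exo-tet attack of the C9' oxygen on a C9 mesylate, so the sensitive C7 carbinol is never an electrophile.
2. Acyclic precursor ⇐ Evans syn-aldol (key C7–C8 bond) of an (S)-oxazolidinone imide with 4-benzyloxy-3,5-dimethoxybenzaldehyde; this sets C7 and C8.
3. Imide ⇐ (R)-3-arylmethyl-4-silyloxybutanoic acid ⇐ alkene cleavage ⇐ Evans benzylation of an N-pentenoyl (R)-oxazolidinone with 4-benzyloxy-3-methoxybenzyl bromide; this sets C8'.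

Assumptions: lignan locants are used (syringyl half: C7 carbinol, C8 ring CH, C9 ring CH2; guaiacyl half: C7' benzylic CH2, C8' ring CH, C9' ring CH2). Both enantiomers of 4-benzyl-2-oxazolidinone are taken as cheap commercial materials.

**Step 1**
Reactants: 1 4-(benzyloxy)-3-methoxybenzyl alcohol
Product: 2 4-(benzyloxy)-3-methoxybenzyl bromide
Conditions: PBr3 (0.4 equiv), Et2O, 0 °C, 1 h; used at once
Reagents that add atoms: phosphorus tribromide, BrP(Br)Br
Why: SN2 bromination of an activated benzylic alcohol through its phosphite ester; the aryl benzyl ether is inert.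

**Step 2**
Reactants: 3 (R)-4-benzyl-2-oxazolidinone; 4 pent-4-enoyl chloride
Product: 6 (R)-4-benzyl-3-(pent-4-enoyl)oxazolidin-2-one, via lithium oxazolidinide 5 (not isolated)
Conditions: n-BuLi, THF, −78 °C; then 4, −78 → 0 °C
Reagents that add atoms: none
Why: N-acylation of the lithiated auxiliary by the acid chloride (nucleophilic acyl substitution).

**Step 3**
Reactants: 6 (R)-4-benzyl-3-(pent-4-enoyl)oxazolidin-2-one; 2 4-(benzyloxy)-3-methoxybenzyl bromide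
Product: 8 (R)-4-benzyl-3-{(S)-2-[4-(benzyloxy)-3-methoxybenzyl]pent-4-enoyl}oxazolidin-2-one, via sodium Z-enolate 7 (not isolated)
Conditions: NaHMDS (1.1 equiv), THF, −78 °C; then 2 (1.4 equiv), −78 → −20 °C
Reagents that add atoms: none
Why: Evans asymmetric alkylation; the chelated Z-enolate is shielded on one face by the C4 benzyl group, so the benzylic bromide enters from the open face and sets C8' as (S) in this imide (R in the target), typically ≥95:5 dr.

**Step 4**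
Reactants: 8 (R)-4-benzyl-3-{(S)-2-[4-(benzyloxy)-3-methoxybenzyl]pent-4-enoyl}oxazolidin-2-one
Product: 9 (S)-2-[4-(benzyloxy)-3-methoxybenzyl]pent-4-en-1-ol
Conditions: LiBH4 (2 equiv), THF, 0 °C → rt
Reagents that add atoms: none
Why: Reductive cleavage of the imide at the exocyclic carbonyl gives the primary alcohol and returns the auxiliary; the stereocentre is not touched.

**Step 5**
Reactants: 9 (S)-2-[4-(benzyloxy)-3-methoxybenzyl]pent-4-en-1-ol
Product: 10 (S)-{[2-(4-(benzyloxy)-3-methoxybenzyl)pent-4-en-1-yl]oxy}(tert-butyl)diphenylsilane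
Conditions: TBDPSCl, imidazole, DMF, rt
Reagents that add atoms: tert-butyldiphenylsilyl chloride, CC(C)(C)[Si](Cl)(c1ccccc1)c1ccccc1
Why: Silylation of the primary alcohol; TBDPS survives the oxidations, the aldol and the hydride steps ahead and is removed by fluoride at the ring closure.

**Step 6**
Reactants: 10 (S)-{[2-(4-(benzyloxy)-3-methoxybenzyl)pent-4-en-1-yl]oxy}(tert-butyl)diphenylsilane
Product: 12 (R)-3-[4-(benzyloxy)-3-methoxybenzyl]-4-[(tert-butyldiphenylsilyl)oxy]butanal, via vicinal diol 11 (not isolated)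
Conditions: OsO4 (2 mol %), NaIO4 (4 equiv), 2,6-lutidine (2 equiv), dioxane/H2O 3:1, rt
Reagents that add atoms: osmium tetroxide, O=[Os](=O)(=O)=O (catalytic oxygen donor); sodium periodate, [Na+].[O-]I(=O)(=O)=O (terminal oxidant that reloads osmium)
Why: Lemieux–Johnson oxidation (dihydroxylation, then glycol cleavage) shortens the terminal alkene to the aldehyde without touching the electron-rich arene; the stereocentre is β to the new carbonyl and cannot epimerise.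

**Step 7**
Reactants: 12 (R)-3-[4-(benzyloxy)-3-methoxybenzyl]-4-[(tert-butyldiphenylsilyl)oxy]butanal
Product: 13 (R)-3-[4-(benzyloxy)-3-methoxybenzyl]-4-[(tert-butyldiphenylsilyl)oxy]butanoic acid
Conditions: NaClO2, NaH2PO4, 2-methyl-2-butene, t-BuOH/H2O, 0 °C → rt
Reagents that add atoms: sodium chlorite, [Na+].[O-]Cl=O
Why: Pinnick oxidation; the alkene scavenger removes HOCl, so the arenes are not chlorinated and the silyl ether survives the buffered medium.

**Step 8**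
Reactants: 13 (R)-3-[4-(benzyloxy)-3-methoxybenzyl]-4-[(tert-butyldiphenylsilyl)oxy]butanoic acid; 14 (S)-4-benzyl-2-oxazolidinone
Product: 16 (S)-4-benzyl-3-{(R)-3-[4-(benzyloxy)-3-methoxybenzyl]-4-[(tert-butyldiphenylsilyl)oxy]butanoyl}oxazolidin-2-one, via pivaloyl mixed anhydride 15 (not isolated)
Conditions: PivCl, Et3N, THF, −20 °C; then LiCl, 14, −20 °C → rt
Reagents that add atoms: none
Why: Mixed-anhydride N-acylation; the auxiliary attacks the unhindered carbonyl of the pivalic anhydride, with no strong base and no risk to the β-stereocentre.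

**Step 9**
Reactants: 17 syringaldehyde (4-hydroxy-3,5-dimethoxybenzaldehyde)
Product: 18 4-(benzyloxy)-3,5-dimethoxybenzaldehyde
Conditions: BnBr, K2CO3, DMF, 60 °C
Reagents that add atoms: benzyl bromide, BrCc1ccccc1
Why: Williamson ether synthesis on the phenoxide.

**Step 10 (key step)**
Reactants: 16 (S)-4-benzyl-3-{(R)-3-[4-(benzyloxy)-3-methoxybenzyl]-4-[(tert-butyldiphenylsilyl)oxy]butanoyl}oxazolidin-2-one; 18 4-(benzyloxy)-3,5-dimethoxybenzaldehyde
Product: 21 (S)-4-benzyl-3-{(2S,3S)-3-[4-(benzyloxy)-3,5-dimethoxyphenyl]-2-[(R)-1-[4-(benzyloxy)-3-methoxyphenyl]-3-[(tert-butyldiphenylsilyl)oxy]propan-2-yl]-3-hydroxypropanoyl}oxazolidin-2-one, via dibutylboron Z-enolate 19 (not isolated), via dibutylboron aldolate 20 (not isolated)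
Conditions: Bu2BOTf (1.2 equiv), i-Pr2NEt (1.4 equiv), CH2Cl2, −78 → 0 °C; then 18, −78 → 0 °C; then pH 7 buffer, MeOH, 30% H2O2, 0 °C
Reagents that add atoms: none
Why: Evans syn-aldol; the Z-boron enolate reacts through a closed Zimmerman–Traxler chair on the face away from the auxiliary benzyl group, so the (S)-auxiliary sets C8 and C7 as the 2,3-syn pair (2S,3S here, 8R and 7S in the target), with the existing C8' centre a spectator.

**Step 11**
Reactants: 21 (aldol adduct, name as in step 10)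
Product: 22 (S)-4-benzyl-3-{(2S,3S)-3-[4-(benzyloxy)-3,5-dimethoxyphenyl]-2-[(R)-1-[4-(benzyloxy)-3-methoxyphenyl]-3-[(tert-butyldiphenylsilyl)oxy]propan-2-yl]-3-[(tert-butyldimethylsilyl)oxy]propanoyl}oxazolidin-2-one
Conditions: TBSOTf, 2,6-lutidine, CH2Cl2, −78 → 0 °C
Reagents that add atoms: tert-butyldimethylsilyl triflate, CC(C)(C)[Si](C)(C)OS(=O)(=O)C(F)(F)F
Why: Silylation of the hindered benzylic hydroxyl under non-basic conditions blocks retro-aldol and keeps C7–O out of the later ring closure.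

**Step 12**
Reactants: 22 (silylated aldol adduct, name as in step 11)
Product: 23 (2R,3R)-3-[4-(benzyloxy)-3-methoxybenzyl]-2-{(S)-[4-(benzyloxy)-3,5-dimethoxyphenyl][(tert-butyldimethylsilyl)oxy]methyl}-4-[(tert-butyldiphenylsilyl)oxy]butan-1-ol
Conditions: LiBH4 (3 equiv), THF, 0 °C → rt
Reagents that add atoms: none
Why: Reductive removal of the auxiliary turns the imide carbonyl into the C9 primary alcohol; no stereocentre is touched (the descriptor at C8 changes only through CIP priorities).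

**Step 13**
Reactants: 23 (alcohol, name as in step 12)
Product: 24 (2R,3R)-3-[4-(benzyloxy)-3-methoxybenzyl]-2-{(S)-[4-(benzyloxy)-3,5-dimethoxyphenyl][(tert-butyldimethylsilyl)oxy]methyl}-4-[(tert-butyldiphenylsilyl)oxy]butyl methanesulfonate
Conditions: MsCl, Et3N, CH2Cl2, 0 °C
Reagents that add atoms: methanesulfonyl chloride, CS(Cl)(=O)=O
Why: Sulfonylation of the only free hydroxyl makes C9 the electrophile for ring closure.

**Step 14**
Reactants: 24 (mesylate, name as in step 13)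
Product: 27 (S)-[4-(benzyloxy)-3,5-dimethoxyphenyl]{(3R,4R)-4-[4-(benzyloxy)-3-methoxybenzyl]tetrahydrofuran-3-yl}methanol, via C9' alkoxide 25 (not isolated), via tetrahydrofuran silyl ether 26 (not isolated)
Conditions: TBAF (4 equiv), THF, 0 °C → rt, then 40 °C until 26 is consumed
Reagents that add atoms: none
Why: Fluoride removes the primary TBDPS group first and the freed alkoxide closes the ring by intramolecular Williamson etherification (5-exo-tet, far faster than the 4-exo path open to the C7 oxygen); the benzylic TBS ether is then cleaved, and both ring-forming carbons are CH2 so no stereocentre changes.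

**Step 15**
Reactants: 27 (tetrahydrofuran alcohol, name as in step 14)
Product: 28 4-[(S)-hydroxy{(3R,4R)-4-[(4-hydroxy-3-methoxyphenyl)methyl]oxolan-3-yl}methyl]-2,6-dimethoxyphenol (target)
Conditions: H2 (1 atm), 10% Pd/C, EtOAc/EtOH, rt; stopped after 2 equiv H2; neutral work-up
Reagents that add atoms: none
Why: Catalytic hydrogenolysis cleaves the two aryl benzyl ethers much faster than the secondary benzylic C–OH under neutral conditions, and the final phenolic carbinol is kept away from acid.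

**Compound list**
1 | 4-(benzyloxy)-3-methoxybenzyl alcohol | COc1cc(CO)ccc1OCc1ccccc1 | starting material
2 | 4-(benzyloxy)-3-methoxybenzyl bromide | COc1cc(CBr)ccc1OCc1ccccc1 | intermediate
3 | (R)-4-benzyl-2-oxazolidinone | O=C1N[C@H](Cc2ccccc2)CO1 | starting material
4 | pent-4-enoyl chloride | C=CCCC(Cl)=O | starting material
5 | lithium (R)-4-benzyl-2-oxooxazolidin-3-ide | [Li+].O=C1[N-][C@H](Cc2ccccc2)CO1 | intermediate (not isolated)
6 | (R)-4-benzyl-3-(pent-4-enoyl)oxazolidin-2-one | C=CCCC(=O)N1[C@H](Cc2ccccc2)COC1=O | intermediate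
7 | sodium (Z)-enolate of 6 | [Na+].C=CC/C=C(\[O-])N1[C@H](Cc2ccccc2)COC1=O | intermediate (not isolated)
8 | (R)-4-benzyl-3-{(S)-2-[4-(benzyloxy)-3-methoxybenzyl]pent-4-enoyl}oxazolidin-2-one | C=CC[C@@H](Cc1ccc(OCc2ccccc2)c(OC)c1)C(=O)N1[C@H](Cc2ccccc2)COC1=O | intermediate
9 | (S)-2-[4-(benzyloxy)-3-methoxybenzyl]pent-4-en-1-ol | C=CC[C@@H](Cc1ccc(OCc2ccccc2)c(OC)c1)CO | intermediate
10 | (S)-{[2-(4-(benzyloxy)-3-methoxybenzyl)pent-4-en-1-yl]oxy}(tert-butyl)diphenylsilane | C=CC[C@@H](Cc1ccc(OCc2ccccc2)c(OC)c1)CO[Si](c1ccccc1)(c1ccccc1)C(C)(C)C | intermediate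
11 | (2RS,4R)-4-[4-(benzyloxy)-3-methoxybenzyl]-5-[(tert-butyldiphenylsilyl)oxy]pentane-1,2-diol | OCC(O)C[C@@H](Cc1ccc(OCc2ccccc2)c(OC)c1)CO[Si](c1ccccc1)(c1ccccc1)C(C)(C)C | intermediate (not isolated)
12 | (R)-3-[4-(benzyloxy)-3-methoxybenzyl]-4-[(tert-butyldiphenylsilyl)oxy]butanal | O=CC[C@@H](Cc1ccc(OCc2ccccc2)c(OC)c1)CO[Si](c1ccccc1)(c1ccccc1)C(C)(C)C | intermediate
13 | (R)-3-[4-(benzyloxy)-3-methoxybenzyl]-4-[(tert-butyldiphenylsilyl)oxy]butanoic acid | OC(=O)C[C@@H](Cc1ccc(OCc2ccccc2)c(OC)c1)CO[Si](c1ccccc1)(c1ccccc1)C(C)(C)C | intermediate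
14 | (S)-4-benzyl-2-oxazolidinone | O=C1N[C@@H](Cc2ccccc2)CO1 | starting material
15 | mixed anhydride of 13 with pivalic acid | CC(C)(C)C(=O)OC(=O)C[C@@H](Cc1ccc(OCc2ccccc2)c(OC)c1)CO[Si](c1ccccc1)(c1ccccc1)C(C)(C)C | intermediate (not isolated)
16 | (S)-4-benzyl-3-{(R)-3-[4-(benzyloxy)-3-methoxybenzyl]-4-[(tert-butyldiphenylsilyl)oxy]butanoyl}oxazolidin-2-one | O=C(C[C@@H](Cc1ccc(OCc2ccccc2)c(OC)c1)CO[Si](c1ccccc1)(c1ccccc1)C(C)(C)C)N1[C@@H](Cc2ccccc2)COC1=O | intermediate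
17 | syringaldehyde | COc1cc(C=O)cc(OC)c1O | starting material
18 | 4-(benzyloxy)-3,5-dimethoxybenzaldehyde | COc1cc(C=O)cc(OC)c1OCc1ccccc1 | intermediate
19 | dibutylboron (Z)-enolate of 16 | CCCCB(CCCC)O/C(=C\[C@@H](Cc1ccc(OCc2ccccc2)c(OC)c1)CO[Si](c1ccccc1)(c1ccccc1)C(C)(C)C)N1[C@@H](Cc2ccccc2)COC1=O | intermediate (not isolated)
20 | O-dibutylboryl aldolate of 21 | O=C(N1[C@@H](Cc2ccccc2)COC1=O)[C@H]([C@H](OB(CCCC)CCCC)c1cc(OC)c(OCc2ccccc2)c(OC)c1)[C@@H](Cc1ccc(OCc2ccccc2)c(OC)c1)CO[Si](c1ccccc1)(c1ccccc1)C(C)(C)C | intermediate (not isolated)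
21 | (S)-4-benzyl-3-{(2S,3S)-3-[4-(benzyloxy)-3,5-dimethoxyphenyl]-2-[(R)-1-[4-(benzyloxy)-3-methoxyphenyl]-3-[(tert-butyldiphenylsilyl)oxy]propan-2-yl]-3-hydroxypropanoyl}oxazolidin-2-one | O=C(N1[C@@H](Cc2ccccc2)COC1=O)[C@H]([C@H](O)c1cc(OC)c(OCc2ccccc2)c(OC)c1)[C@@H](Cc1ccc(OCc2ccccc2)c(OC)c1)CO[Si](c1ccccc1)(c1ccccc1)C(C)(C)C | intermediate
22 | C7-O-tert-butyldimethylsilyl ether of 21 (2S,3S; side chain R; auxiliary S) | O=C(N1[C@@H](Cc2ccccc2)COC1=O)[C@H]([C@H](O[Si](C)(C)C(C)(C)C)c1cc(OC)c(OCc2ccccc2)c(OC)c1)[C@@H](Cc1ccc(OCc2ccccc2)c(OC)c1)CO[Si](c1ccccc1)(c1ccccc1)C(C)(C)C | intermediate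
23 | (2R,3R)-3-[4-(benzyloxy)-3-methoxybenzyl]-2-{(S)-[4-(benzyloxy)-3,5-dimethoxyphenyl][(tert-butyldimethylsilyl)oxy]methyl}-4-[(tert-butyldiphenylsilyl)oxy]butan-1-ol | OC[C@H]([C@H](O[Si](C)(C)C(C)(C)C)c1cc(OC)c(OCc2ccccc2)c(OC)c1)[C@@H](Cc1ccc(OCc2ccccc2)c(OC)c1)CO[Si](c1ccccc1)(c1ccccc1)C(C)(C)C | intermediate
24 | methanesulfonate of 23 (2R,3R; carbinol S) | CS(=O)(=O)OC[C@H]([C@H](O[Si](C)(C)C(C)(C)C)c1cc(OC)c(OCc2ccccc2)c(OC)c1)[C@@H](Cc1ccc(OCc2ccccc2)c(OC)c1)CO[Si](c1ccccc1)(c1ccccc1)C(C)(C)C | intermediate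
25 | tetrabutylammonium C9' alkoxide from 24 (TBDPS removed, mesylate and TBS in place) | CCCC[N+](CCCC)(CCCC)CCCC.CS(=O)(=O)OC[C@H]([C@H](O[Si](C)(C)C(C)(C)C)c1cc(OC)c(OCc2ccccc2)c(OC)c1)[C@@H](Cc1ccc(OCc2ccccc2)c(OC)c1)C[O-] | intermediate (not isolated)
26 | tert-butyldimethylsilyl ether of 27: {(S)-[4-(benzyloxy)-3,5-dimethoxyphenyl][(3R,4R)-4-(4-(benzyloxy)-3-methoxybenzyl)tetrahydrofuran-3-yl]methoxy}(tert-butyl)dimethylsilane | COc1cc(C[C@H]2COC[C@@H]2[C@H](O[Si](C)(C)C(C)(C)C)c2cc(OC)c(OCc3ccccc3)c(OC)c2)ccc1OCc1ccccc1 | intermediate (not isolated)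
27 | (S)-[4-(benzyloxy)-3,5-dimethoxyphenyl]{(3R,4R)-4-[4-(benzyloxy)-3-methoxybenzyl]tetrahydrofuran-3-yl}methanol | COc1cc(C[C@H]2COC[C@@H]2[C@H](O)c2cc(OC)c(OCc3ccccc3)c(OC)c2)ccc1OCc1ccccc1 | intermediate
28 | 4-[(S)-hydroxy{(3R,4R)-4-[(4-hydroxy-3-methoxyphenyl)methyl]oxolan-3-yl}methyl]-2,6-dimethoxyphenol | COc1cc(C[C@H]2COC[C@@H]2[C@H](O)c2cc(OC)c(O)c(OC)c2)ccc1O | target

**Totals**
Total step count: 15. Longest linear sequence: 13 steps (3 → 28 through steps 2–8 and 10–15; equally 1 → 28 through steps 1, 3–8 and 10–15).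

**Three steps most likely to fail, each with a fallback**

Step 10 (aldol of a β-branched, hindered imide; risk of low conversion or retro-aldol on work-up). The fallback sets out from acid 13 and comes back at alcohol 23. Acid 13 is coupled with (S)-4-benzylthiazolidine-2-thione (EDCI, DMAP, CH2Cl2) to give the N-acyl thiazolidinethione F1. Soft enolisation with TiCl4, i-Pr2NEt and N-methylpyrrolidinone in CH2Cl2 at 0 °C gives the more nucleophilic chlorotitanium enolate, which adds to aldehyde 18 in the Evans-syn sense and gives the thioimide aldol F2 with the same C7/C8 configuration. TBSOTf and 2,6-lutidine give the silyl ether F3. The thiazolidinethione is a far better leaving group than the oxazolidinone, so NaBH4 in THF/EtOH reduces F3 directly to 23.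

Step 12 (hydride may attack the ring carbonyl of the very congested imide 22 instead of the acyl carbonyl). The fallback sets out from aldol 21 and comes back at mesylate 24. The free aldol 21 is reduced before silylation (LiBH4, MeOH, THF, 0 °C), where the β-hydroxyl assists delivery and the substrate is less crowded, giving the 1,3-diol F4. The primary hydroxyl is mesylated selectively (MsCl 1.05 equiv, 2,4,6-collidine, CH2Cl2, −20 °C) to give the hydroxy mesylate F5. TBSOTf and 2,6-lutidine then silylate the benzylic hydroxyl and give 24.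

Step 14 (order of desilylation is not guaranteed; possible oxetane formation from the C7 oxygen or attack of fluoride on the mesylate). The fallback sets out from aldol 21 and comes back at 26, which is then desilylated with TBAF to 27 as in the second half of step 14. Aldol 21 is treated with TBAF buffered with AcOH in THF: loss of the TBDPS group gives the γ-hydroxy imide F6, which is not isolated because its C9' hydroxyl closes onto the imide carbonyl and expels auxiliary 14, giving the trans hydroxy lactone F7. TBSOTf and 2,6-lutidine give the silyloxy lactone F8. LiAlH4 (THF, 0 °C) opens it to the 1,4-diol F9, in which both ring-forming hydroxyls are primary and the C7 oxygen is masked. Mitsunobu cyclodehydration (PPh3, DIAD, THF) then closes the tetrahydrofuran without any fluoride or sulfonate and gives 26.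

**Further compounds**
F1 | step 10 | (R)-1-[(S)-4-benzyl-2-thioxothiazolidin-3-yl]-3-[4-(benzyloxy)-3-methoxybenzyl]-4-[(tert-butyldiphenylsilyl)oxy]butan-1-one | O=C(C[C@@H](Cc1ccc(OCc2ccccc2)c(OC)c1)CO[Si](c1ccccc1)(c1ccccc1)C(C)(C)C)N1[C@@H](Cc2ccccc2)CSC1=S
F2 | step 10 | (2S,3S)-1-[(S)-4-benzyl-2-thioxothiazolidin-3-yl]-3-[4-(benzyloxy)-3,5-dimethoxyphenyl]-2-[(R)-1-[4-(benzyloxy)-3-methoxyphenyl]-3-[(tert-butyldiphenylsilyl)oxy]propan-2-yl]-3-hydroxypropan-1-one | O=C(N1[C@@H](Cc2ccccc2)CSC1=S)[C@H]([C@H](O)c1cc(OC)c(OCc2ccccc2)c(OC)c1)[C@@H](Cc1ccc(OCc2ccccc2)c(OC)c1)CO[Si](c1ccccc1)(c1ccccc1)C(C)(C)C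
F3 | step 10 | C7-O-tert-butyldimethylsilyl ether of F2 | O=C(N1[C@@H](Cc2ccccc2)CSC1=S)[C@H]([C@H](O[Si](C)(C)C(C)(C)C)c1cc(OC)c(OCc2ccccc2)c(OC)c1)[C@@H](Cc1ccc(OCc2ccccc2)c(OC)c1)CO[Si](c1ccccc1)(c1ccccc1)C(C)(C)C
F4 | step 12 | (1S,2R)-1-[4-(benzyloxy)-3,5-dimethoxyphenyl]-2-{(R)-1-[4-(benzyloxy)-3-methoxyphenyl]-3-[(tert-butyldiphenylsilyl)oxy]propan-2-yl}propane-1,3-diol | OC[C@H]([C@H](O)c1cc(OC)c(OCc2ccccc2)c(OC)c1)[C@@H](Cc1ccc(OCc2ccccc2)c(OC)c1)CO[Si](c1ccccc1)(c1ccccc1)C(C)(C)C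
F5 | step 12 | (2R,3S)-3-[4-(benzyloxy)-3,5-dimethoxyphenyl]-2-{(R)-1-[4-(benzyloxy)-3-methoxyphenyl]-3-[(tert-butyldiphenylsilyl)oxy]propan-2-yl}-3-hydroxypropyl methanesulfonate | CS(=O)(=O)OC[C@H]([C@H](O)c1cc(OC)c(OCc2ccccc2)c(OC)c1)[C@@H](Cc1ccc(OCc2ccccc2)c(OC)c1)CO[Si](c1ccccc1)(c1ccccc1)C(C)(C)C
F6 | step 14 | (S)-4-benzyl-3-{(2S,3S)-3-[4-(benzyloxy)-3,5-dimethoxyphenyl]-2-[(R)-1-[4-(benzyloxy)-3-methoxyphenyl]-3-hydroxypropan-2-yl]-3-hydroxypropanoyl}oxazolidin-2-one | O=C(N1[C@@H](Cc2ccccc2)COC1=O)[C@H]([C@H](O)c1cc(OC)c(OCc2ccccc2)c(OC)c1)[C@@H](Cc1ccc(OCc2ccccc2)c(OC)c1)CO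
F7 | step 14 | (3S,4R)-4-[4-(benzyloxy)-3-methoxybenzyl]-3-{(S)-[4-(benzyloxy)-3,5-dimethoxyphenyl](hydroxy)methyl}dihydrofuran-2(3H)-one | O=C1OC[C@H](Cc2ccc(OCc3ccccc3)c(OC)c2)[C@H]1[C@H](O)c1cc(OC)c(OCc2ccccc2)c(OC)c1
F8 | step 14 | (3S,4R)-4-[4-(benzyloxy)-3-methoxybenzyl]-3-{(S)-[4-(benzyloxy)-3,5-dimethoxyphenyl][(tert-butyldimethylsilyl)oxy]methyl}dihydrofuran-2(3H)-one | O=C1OC[C@H](Cc2ccc(OCc3ccccc3)c(OC)c2)[C@H]1[C@H](O[Si](C)(C)C(C)(C)C)c1cc(OC)c(OCc2ccccc2)c(OC)c1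
F9 | step 14 | (2R,3R)-2-[4-(benzyloxy)-3-methoxybenzyl]-3-{(S)-[4-(benzyloxy)-3,5-dimethoxyphenyl][(tert-butyldimethylsilyl)oxy]methyl}butane-1,4-diol | OC[C@H]([C@H](O[Si](C)(C)C(C)(C)C)c1cc(OC)c(OCc2ccccc2)c(OC)c1)[C@@H](Cc1ccc(OCc2ccccc2)c(OC)c1)CO
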